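## Retrosynthetic overview
1. Last bond, C1–styryl: a tertiary nitro group is replaced by a radical reaction anti to the C6 aryl group. This sets the quaternary centre.
2. C5–H comes from decarbonylation of a cyclohexenecarbaldehyde.
3. Key step: the nitronate of 5-nitrohexan-2-one acts as a masked ketone acyl anion. It attacks the β-carbon of a coumarinyl acrolein under iminium catalysis, forming C1–C6 and setting C6. In the same flask an enamine aldol condensation on the methyl ketone forms C4=C5 and closes the cyclohexene.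
4. Both coumarin units come from one 6-bromo-7-methoxycoumarin through two Heck reactions (acrolein acetal, phenyl vinyl sulfone).
5. Ring order: the two pyranone rings first (Wittig–lactonisation), the cyclohexene last.

Assumption: 5-bromo-2-hydroxy-4-methoxybenzaldehyde is taken as a catalogue compound. Cyclohexene atoms are labelled C1 (quaternary), C2, C3, C4(Me)=C5, C6 (aryl-bearing). In the target C1 is R and C6 is S, with the aryl group trans to the styryl group and cis to the C1 methyl.

## Route

Step 1
Reactants: 1 5-bromo-2-hydroxy-4-methoxybenzaldehyde; 2 ethyl (triphenyl-λ5-phosphanylidene)acetate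
Product: 4 6-bromo-7-methoxy-2H-chromen-2-one, via E-cinnamate ester 3 (not isolated)
Conditions: PhNEt2, 210 °C, 4 h
Reagents that add atoms: none
Why: Wittig olefination gives the o-hydroxycinnamate, which at this temperature isomerises from E to Z and lactonises (standard salicylaldehyde-to-coumarin annulation); the aryl bromide and methyl ether are inert and no stereocentre forms.

Step 2
Reactants: 4 6-bromo-7-methoxy-2H-chromen-2-one; 5 3,3-diethoxyprop-1-ene (acrolein diethyl acetal)
Product: 7 (E)-3-(7-methoxy-2-oxo-2H-chromen-6-yl)prop-2-enal, via E-allylic acetal 6 (not isolated)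
Conditions: Pd(OAc)2 (3 mol %), n-Bu4NOAc, K2CO3, KCl, DMF, 90 °C; then 2 M HCl, rt
Reagents that add atoms: water, O
Why: Mizoroki–Heck reaction at the terminal alkene under acetate/carbonate conditions gives the E-cinnamyl acetal rather than the propanoate ester, and the acid work-up hydrolyses the acetal and recloses any opened lactone.

Step 3
Reactants: 8 nitroethane; 9 but-3-en-2-one (methyl vinyl ketone)
Product: 10 5-nitrohexan-2-one (racemic)
Conditions: 8 (5 equiv), Amberlyst A-21, neat, 0 °C to rt
Reagents that add atoms: none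
Why: Base-catalysed nitro-Michael addition, with excess nitroethane to suppress double addition; the nitro-bearing stereocentre is racemic and is erased in step 7.

Step 4
Reactants: 7 (E)-3-(7-methoxy-2-oxo-2H-chromen-6-yl)prop-2-enal; 10 5-nitrohexan-2-one
Product: 13 (6S)-6-(7-methoxy-2-oxo-2H-chromen-6-yl)-2,5-dimethyl-5-nitrocyclohex-1-ene-1-carbaldehyde (both C5 epimers), via Michael adduct 11 (not isolated), via aldol 12 (not isolated)
Conditions: (R)-2-[diphenyl(trimethylsilyloxy)methyl]pyrrolidine (20 mol %), PhCO2H (20 mol %), 10 (2 equiv), MeOH, 25 °C, 72 h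
Reagents that add atoms: none
Why: In this domino nitro-Michael/aldol condensation (iminium then enamine catalysis, known for γ-nitroketones and enals), the nitronate of 10, a masked acyl anion of hexane-2,5-dione, joins its carbon to the equally electrophilic enal β-carbon from the Re face left open by the (R)-catalyst (sets C6), and the enamine then closes on the methyl ketone and loses water, while the nitro carbon forms as an epimer mixture that does not matter.

Step 5
Reactants: 13 (6S)-6-(7-methoxy-2-oxo-2H-chromen-6-yl)-2,5-dimethyl-5-nitrocyclohex-1-ene-1-carbaldehyde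
Product: 14 6-[(1R)-3,6-dimethyl-6-nitrocyclohex-2-en-1-yl]-7-methoxy-2H-chromen-2-one (both C6 epimers)
Conditions: RhCl(PPh3)3 (1.1 equiv), PhMe, 110 °C, Ar
Reagents that add atoms: none
Why: Tsuji–Wilkinson decarbonylation (C–H insertion, CO extrusion, alkenyl–H reductive elimination) keeps the double bond at C4=C5 and leaves C6 untouched, and the stoichiometric reagent keeps the temperature low enough for the tertiary nitro group (the descriptor changes only through CIP priorities).

Step 6
Reactants: 4 6-bromo-7-methoxy-2H-chromen-2-one; 15 phenyl vinyl sulfone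
Product: 16 6-[(E)-2-(phenylsulfonyl)ethenyl]-7-methoxy-2H-chromen-2-one
Conditions: Pd(OAc)2 (5 mol %), P(o-tol)3 (10 mol %), Et3N, DMF, 100 °C
Reagents that add atoms: none
Why: Mizoroki–Heck reaction of an aryl bromide at the β-carbon of an electron-poor terminal alkene gives the E-styryl sulfone.

Step 7
Reactants: 14 6-[(1R)-3,6-dimethyl-6-nitrocyclohex-2-en-1-yl]-7-methoxy-2H-chromen-2-one; 16 6-[(E)-2-(phenylsulfonyl)ethenyl]-7-methoxy-2H-chromen-2-one
Product: 17 6-[(1S,6R)-6-[(E)-2-(7-methoxy-2-oxo-2H-chromen-6-yl)ethenyl]-3,6-dimethylcyclohex-2-en-1-yl]-7-methoxy-2H-chromen-2-one (target)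
Conditions: 16 (3 equiv), (Bu3Sn)2 (1.5 equiv), AIBN (0.3 equiv in portions), PhH (1 M), 80 °C, dark
Reagents that add atoms: none
Why: Proposed new method: Bu3Sn• attacks the nitro oxygen and the adduct fragments to the tertiary C1 radical and Bu3SnONO (as in tin-mediated denitration and denitrative allylation of tertiary nitroalkanes), the nucleophilic radical adds to the sulfonyl-bearing carbon of 16 to give a benzylic radical that expels PhSO2• (E-selective radical addition–elimination known for β-sulfonylstyrenes), PhSO2• regenerates Bu3Sn• from (Bu3Sn)2, and both epimers of 14 give the same planar radical, which is attacked anti to the pseudo-axial C6 aryl group so that the styryl group ends trans to it (C1 = R).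

## Compound list
1 | 5-bromo-2-hydroxy-4-methoxybenzaldehyde | COc1cc(O)c(C=O)cc1Br | starting material
2 | ethyl (triphenyl-λ5-phosphanylidene)acetate | CCOC(=O)C=P(c1ccccc1)(c1ccccc1)c1ccccc1 | starting material
3 | ethyl (E)-3-(5-bromo-2-hydroxy-4-methoxyphenyl)prop-2-enoate | CCOC(=O)/C=C/c1cc(Br)c(OC)cc1O | intermediate
4 | 6-bromo-7-methoxy-2H-chromen-2-one | COc1cc2oc(=O)ccc2cc1Br | intermediate
5 | 3,3-diethoxyprop-1-ene | C=CC(OCC)OCC | starting material
6 | 6-[(E)-3,3-diethoxyprop-1-enyl]-7-methoxy-2H-chromen-2-one | CCOC(OCC)/C=C/c1cc2ccc(=O)oc2cc1OC | intermediate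
7 | (E)-3-(7-methoxy-2-oxo-2H-chromen-6-yl)prop-2-enal | O=C/C=C/c1cc2ccc(=O)oc2cc1OC | intermediate
8 | nitroethane | CC[N+](=O)[O-] | starting material
9 | but-3-en-2-one | C=CC(C)=O | starting material
10 | 5-nitrohexan-2-one (racemic) | CC(=O)CCC(C)[N+](=O)[O-] | intermediate
11 | (3R)-3-(7-methoxy-2-oxo-2H-chromen-6-yl)-4-methyl-4-nitro-7-oxooctanal (both C4 epimers) | O=CC[C@H](c1cc2ccc(=O)oc2cc1OC)C(C)(CCC(C)=O)[N+](=O)[O-] | intermediate
12 | (6R)-2-hydroxy-6-(7-methoxy-2-oxo-2H-chromen-6-yl)-2,5-dimethyl-5-nitrocyclohexane-1-carbaldehyde (other centres mixed) | [O-][N+](=O)C1(C)CCC(C)(O)C(C=O)[C@@H]1c1cc2ccc(=O)oc2cc1OC | intermediate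
13 | (6S)-6-(7-methoxy-2-oxo-2H-chromen-6-yl)-2,5-dimethyl-5-nitrocyclohex-1-ene-1-carbaldehyde (both C5 epimers) | [O-][N+](=O)C1(C)CCC(C)=C(C=O)[C@@H]1c1cc2ccc(=O)oc2cc1OC | intermediate
14 | 6-[(1R)-3,6-dimethyl-6-nitrocyclohex-2-en-1-yl]-7-methoxy-2H-chromen-2-one (both C6 epimers) | [O-][N+](=O)C1(C)CCC(C)=C[C@@H]1c1cc2ccc(=O)oc2cc1OC | intermediate
15 | phenyl vinyl sulfone | C=CS(=O)(=O)c1ccccc1 | starting material
16 | 6-[(E)-2-(phenylsulfonyl)ethenyl]-7-methoxy-2H-chromen-2-one | COc1cc2oc(=O)ccc2cc1/C=C/S(=O)(=O)c1ccccc1 | intermediate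
17 | 6-[(1S,6R)-6-[(E)-2-(7-methoxy-2-oxo-2H-chromen-6-yl)ethenyl]-3,6-dimethylcyclohex-2-en-1-yl]-7-methoxy-2H-chromen-2-one | COc1cc2oc(=O)ccc2cc1/C=C/[C@@]1(C)CCC(C)=C[C@@H]1c1cc2ccc(=O)oc2cc1OC | target

## Step count and risks
Total steps: 7. Longest linear sequence: 5 (steps 1, 2, 4, 5, 7).

**Step 7 (highest risk).** The hindered C1 radical may undergo a 1,2-aryl shift to the allylic C6 radical before it is trapped. The doubly activated C6–H may also be abstracted. The fallback sets out from 14 and comes back at 17.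
- The radical is caught by the much faster acceptor (E)-1,2-bis(phenylsulfonyl)ethene ((Bu3Sn)2, AIBN, PhH, 80 °C). This gives 6-[(1S,6S)-3,6-dimethyl-6-[(E)-2-(phenylsulfonyl)ethenyl]cyclohex-2-en-1-yl]-7-methoxy-2H-chromen-2-one F3.
- Radical sulfone-to-tin exchange (Bu3SnH, AIBN) gives tributyl{(E)-2-[(1S,2S)-2-(7-methoxy-2-oxo-2H-chromen-6-yl)-1,4-dimethylcyclohex-3-en-1-yl]ethenyl}stannane F4.
- Stille coupling of this stannane with 4 (Pd(PPh3)4, CuI, CsF, DMF, 45 °C) makes the aryl–vinyl bond and gives 17.

**Step 4.** The secondary nitronate may add too slowly to the electron-rich iminium ion, or the aldol on the ketone may stall. The fallback sets out from 7, 8 and 9 and comes back at 11.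
- The same catalyst adds the unhindered nitroethane 8 to 7. This gives (3R)-3-(7-methoxy-2-oxo-2H-chromen-6-yl)-4-nitropentanal F1.
- The nitronate of this aldehyde (KF on alumina, MeCN, 0 °C) then builds the fully substituted nitro carbon in a separate nitro-Michael addition to 9, giving 11.
- Pyrrolidinium acetate closes 11 to 13.

**Step 5.** The formyl group on a tetrasubstituted alkene next to the aryl group may resist rhodium insertion below the temperature at which HNO2 is lost. The fallback sets out from 7 and 10 and comes back at 14 without passing 13.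
- Oxidative carbene catalysis converts 7 into its α,β-unsaturated acyl azolium. Conditions are an aminoindanol-derived N-mesityl triazolium salt, DBU, LiCl and 3,3',5,5'-tetra-tert-butyldiphenoquinone in THF.
- Nitronate Michael addition, aldol and lactonisation give the cis-fused β-lactone (2R)-2-(7-methoxy-2-oxo-2H-chromen-6-yl)-3,6-dimethyl-3-nitro-7-oxabicyclo[4.2.0]octan-8-one F2.
- Heating in toluene at 110 °C extrudes CO2 to give 14.

## Further compounds
F1 | step 4 | (3R)-3-(7-methoxy-2-oxo-2H-chromen-6-yl)-4-nitropentanal (both C4 epimers) | O=CC[C@H](c1cc2ccc(=O)oc2cc1OC)C(C)[N+](=O)[O-]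
F2 | step 5 | (2R)-2-(7-methoxy-2-oxo-2H-chromen-6-yl)-3,6-dimethyl-3-nitro-7-oxabicyclo[4.2.0]octan-8-one (cis-fused, acyl carbon trans to aryl, nitro carbon mixed) | [O-][N+](=O)C1(C)CC[C@@]2(C)OC(=O)[C@H]2[C@@H]1c1cc2ccc(=O)oc2cc1OC
F3 | step 7 | 6-[(1S,6S)-3,6-dimethyl-6-[(E)-2-(phenylsulfonyl)ethenyl]cyclohex-2-en-1-yl]-7-methoxy-2H-chromen-2-one | O=S(=O)(/C=C/[C@@]1(C)CCC(C)=C[C@@H]1c1cc2ccc(=O)oc2cc1OC)c1ccccc1
F4 | step 7 | tributyl{(E)-2-[(1S,2S)-2-(7-methoxy-2-oxo-2H-chromen-6-yl)-1,4-dimethylcyclohex-3-en-1-yl]ethenyl}stannane | CCCC[Sn](CCCC)(CCCC)/C=C/[C@@]1(C)CCC(C)=C[C@@H]1c1cc2ccc(=O)oc2cc1OC
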